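## The problem

Pentabromopseudilin 16 is a small biaryl in which C6 of a phenol is bonded to C2' of a 1H-pyrrole; the phenol carries bromine at C2 and C4, and the pyrrole carries bromine at C3', C4' and C5'. It has no stereocentre, so there is nothing for one centre to control in another. Every selectivity question is one of position: where the aryl–pyrrole bond lies relative to the hydroxyl group, and which carbons bear bromine. The fragile parts are the electron-rich N–H pyrrole (acid and oxidants), the free phenol next to the biaryl bond, and five C–Br bonds that are at risk under excess organolithium, zerovalent palladium or reducing conditions. The three pyrrole bromines fill every free pyrrole position, so they can go on last by exhaustive electrophilic bromination, provided the phenol ring is already blocked ortho and para to oxygen. The real target is therefore 2,4-dibromo-6-(1H-pyrrol-2-yl)phenol 15. Its phenol ring makes the key step possible: the stretch C2(Br)–C3(H)–C4(Br)–C5(H) has exactly the substitution of C3–C6 of 3,5-dibromo-2-pyrone 2, and the remaining pair C1(OH)–C6(pyrrolyl) is a two-carbon unit at the alkyne oxidation level with oxygen on one carbon and the heteroaryl on the other.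

## Retrosynthesis

**16 to 15.** The three pyrrole C–Br bonds (C3', C4', C5') are cut first. Carrying a tribromopyrrole through the route would expose its C–Br bonds to lithium amides and palladium and would make the pyrrolyl alkyne a poor nucleophile. Precursor 15 is lighter by three bromines and has an unsubstituted pyrrole. The forward step only has to brominate every free pyrrole position of 15. The phenol ring already carries bromine at both positions activated by oxygen, so it cannot compete.

**15 to 13.** The O–Si and N–C(O) bonds of the protecting groups are cut, with the N–H silyl ether 14 as the stage between. The silyl group on oxygen is what the ynol ether chemistry leaves behind, and the tert-butyl carbamate on nitrogen tempers the pyrrole during the cycloaddition. Nothing is simplified in the skeleton here. The forward step needs two mild nucleophilic cleavages that leave the aryl bromides alone.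

**13 to 2 and 11.** The phenol ring is opened at C1–C2 and C5–C6, by way of the bridged lactone 12. The neighbouring cut, the biaryl bond C6–C2', would need a trihalogenated phenol and a cross-coupling that tells three carbon–halogen bonds apart. Building the pyrrole onto a preformed arene leads to the roads discussed below. The benzannulation instead fixes all four substituents of the benzene ring by the connectivity of two simple partners, each with one ring fewer than 13: pyrone 2 supplies C2–C5 with both bromines, and siloxyalkyne 11 supplies C1 with its oxygen and C6 with the pyrrole. The forward reaction must be regioselective (the silyloxy carbon must bond to the brominated C3 of 2) and must end in decarboxylation.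

**11 to 8.** The C(sp)–O bond and the O–Si bond are cut, which leaves the plain terminal alkyne 8. Forward, 8 is deprotonated to acetylide 9, which takes up one oxygen atom to give ynolate 10, and 10 is silylated on oxygen. The other entry to ynolates, homologation of an ester, needs excess alkyllithium and would not spare the carbamate. The amide base used here should.

**8 to 7 to 5 and 6.** The C2'–C(sp) bond is cut, which leads to bromide 5 and ethynyltrimethylsilane 6, with silylalkyne 7 between. One-carbon homologation of an N-acylated 2-formylpyrrole was set aside: it needs either basic methanol, which strips an N-acyl group from a 2-formylpyrrole, or an alkoxide adduct next to the carbamate, which invites acyl migration. The cross-coupling meets neither problem and takes place before any aryl bromide is present. Bromide 5 comes from pyrrole 3 by bromination to the labile 2-bromopyrrole 4 and immediate N-acylation, so this branch starts from the simplest heterocycle available.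

**2 to 1.** The C5–Br and C3–Br bonds of the pyrone are cut and a carboxyl group is restored at C5. Coumalic acid 1 is a bulk chemical and gives 2 in one operation by bromodecarboxylation together with bromination next to the lactone carbonyl.

## Roads not taken

**Alternative 1:** Trofimov pyrrole synthesis. The cut removes C4' and C5' of the pyrrole as acetylene A2 and forms C3'–C4' and N1'–C5'. Nitrogen, C2', C3' and the aryl group come from (E)-1-(2-methoxyphenyl)ethanone oxime A1. In KOH/DMSO the oxime A1 adds to A2, the O-vinyl oxime rearranges sigmatropically, and the imino aldehyde cyclises to 2-(2-methoxyphenyl)-1H-pyrrole A3.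
- Merits: arylpyrrole A3 holds the whole carbon skeleton one step after oxime A1. O-Demethylation of A3 and one exhaustive bromination would finish the synthesis in about three steps from A1, because the hydroxyl group directs bromine to exactly C2 and C4 and the pyrrole takes the other three.
- Weak points: A2 is handled in hot superbase; N-vinylation of A3 competes; no bromine can be present during ring formation, since aryl bromides would not survive hot hydroxide in DMSO; and the methyl ether of A3 must be cleaved with a strong Lewis acid in the presence of a pyrrole.
- Comparison: this road is clearly shorter and cheaper than the chosen plan. For this target the late bromination pattern is also the naturally favoured one, so the regiochemical argument for the benzannulation is weak. The chosen plan can only set against it that it avoids pressurised acetylene and superbase, that the arene bromines are placed by construction, and that the two rings are halogenated in separate operations, which would allow patterns that directing effects do not give.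

**Alternative 2:** Azomethine ylide (3+2) cycloaddition. The cut forms C2'–C3' and C4'–C5'. The N-metalated ylide from ethyl N-[(E)-(3,5-dibromo-2-methoxyphenyl)methylidene]glycinate A4, made with AgOAc (monovalent silver) and triethylamine, adds across (E)-1,2-bis(phenylsulfonyl)ethene A5. DBU then expels two sulfinate leaving groups to give ethyl 5-(3,5-dibromo-2-methoxyphenyl)-1H-pyrrole-2-carboxylate A6.
- Merits: the arene bromines are already in place in imine A4; the conditions are mild and need no palladium; the aryl bromides are tolerated.
- Weak points: pyrrole ester A6 carries an ester that the target lacks, which must be hydrolysed and removed or replaced by bromine; the two phenylsulfonyl groups of bis-sulfone A5 are discarded; the methyl ether must still be cleaved.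
- Comparison: at about five steps from imine A4 this road is shorter than the chosen plan, and it fixes the arene bromines just as securely. The chosen plan sets against it only that it builds the pyrrole-bearing carbon without a superfluous carboxyl group and without a demethylation at the end.

**Alternative 3:** Lactam acylation and recyclisation. The cut forms C2'–C3' by Claisen acylation of the sodium enolate of 1-vinylpyrrolidin-2-one A7 with methyl 3,5-dibromo-2-methoxybenzoate A8. Hot hydrochloric acid then removes the vinyl group, opens the lactam, decarboxylates the keto acid and closes N1'–C2' to 5-(3,5-dibromo-2-methoxyphenyl)-3,4-dihydro-2H-pyrrole A9.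
- Merits: lactam A7 and ester A8 are cheap, the chemistry is robust and scalable, no transition metal is needed, and the aryl bromides of A8 survive both stages.
- Weak points: A9 is a pyrroline and must lose H2 to become a pyrrole. Catalytic dehydrogenation endangers the C–Br bonds, and quinone or oxide oxidants are often inefficient on 1-pyrrolines. A demethylation is still needed.
- Comparison: the length is similar to or shorter than the chosen plan. The chosen plan sets against it that the pyrrole is at the correct oxidation level from the first step, so no oxidation has to be carried out on a polybrominated intermediate such as A9.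

Key step: step 6

## Route

Remark on the chemistry: 16 has no stereocentre. The two bridgehead carbons of the transient cycloadduct 12 are the only stereogenic atoms on the route; 12 forms as a racemate and loses them with CO2.

Step 1
Reactants: 1 coumalic acid
Product: 2 3,5-dibromo-2H-pyran-2-one
Conditions: NBS (2.5 equiv), LiOAc, MeCN/H2O, rt
Reagents that add atoms: N-bromosuccinimide, O=C1CCC(=O)N1Br
Why: Hunsdiecker-type bromodecarboxylation at C5 (ipso attack of electrophilic bromine on the vinylogous carboxylate with loss of CO2) together with electrophilic bromination at C3, next to the lactone carbonyl; this is an established one-step route to 2.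

Step 2
Reactants: 3 pyrrole
Product: 5 tert-butyl 2-bromopyrrole-1-carboxylate, via 2-bromo-1H-pyrrole 4 (not isolated)
Conditions: 1,3-dibromo-5,5-dimethylhydantoin (0.5 equiv), THF, −78 °C; then Et3N, Boc2O, DMAP (cat.), −78 °C → rt
Reagents that add atoms: 1,3-dibromo-5,5-dimethylhydantoin, CC1(C)N(Br)C(=O)N(Br)C1=O; di-tert-butyl dicarbonate, CC(C)(C)OC(=O)OC(=O)OC(C)(C)C
Why: Electrophilic aromatic bromination of pyrrole at C2 at low temperature, followed in the same flask by DMAP-catalysed N-acylation, which stabilises the labile bromopyrrole 4; this is a known one-pot sequence, and 5 is kept cold in solution until used.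

Step 3
Reactants: 5 tert-butyl 2-bromopyrrole-1-carboxylate; 6 ethynyltrimethylsilane
Product: 7 tert-butyl 2-[(trimethylsilyl)ethynyl]pyrrole-1-carboxylate
Conditions: Pd(PPh3)2Cl2 (cat.), CuI (cat.), Et3N, THF, rt → 45 °C
Reagents that add atoms: none
Why: Sonogashira coupling; zerovalent palladium inserts readily into the C2–Br bond of the N-acylated pyrrole, the carbamate tolerates the amine base, and the temperature is kept low because 5 is thermally labile.

Step 4
Reactants: 7 tert-butyl 2-[(trimethylsilyl)ethynyl]pyrrole-1-carboxylate
Product: 8 tert-butyl 2-ethynylpyrrole-1-carboxylate
Conditions: K2CO3 (0.2 equiv), MeOH, 0 °C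
Reagents that add atoms: none
Why: Base-catalysed protodesilylation of an alkynylsilane by methanol; catalytic carbonate at 0 °C for a short time should not methanolyse the carbamate, since the ring carries no acyl group to activate it.

Step 5
Reactants: 8 tert-butyl 2-ethynylpyrrole-1-carboxylate
Product: 11 tert-butyl 2-[(triisopropylsilyloxy)ethynyl]pyrrole-1-carboxylate, via lithium acetylide 9 (not isolated), via lithium ynolate 10 (not isolated)
Conditions: LiN(SiMe3)2, THF, −78 °C; t-BuOOLi (from t-BuOOH and LiN(SiMe3)2, THF), −78 → 0 °C; TIPSOTf, −78 → 0 °C
Reagents that add atoms: tert-butyl hydroperoxide, CC(C)(C)OO; triisopropylsilyl trifluoromethanesulfonate, CC(C)[Si](OS(=O)(=O)C(F)(F)F)(C(C)C)C(C)C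
Why: The silylamide deprotonates the alkyne, the acetylide carbon attacks the lithiated oxygen of lithium tert-butyl peroxide and expels tert-butoxide (the established oxidation of lithium acetylides to ynolates), and the bulky silyl triflate silylates the ambident ynolate on oxygen to give the siloxyalkyne and not the C-silyl ketene; the non-nucleophilic base should spare the carbamate.

Step 6
Reactants: 2 3,5-dibromo-2H-pyran-2-one; 11 tert-butyl 2-[(triisopropylsilyloxy)ethynyl]pyrrole-1-carboxylate
Product: 13 tert-butyl 2-[3,5-dibromo-2-(triisopropylsilyloxy)phenyl]pyrrole-1-carboxylate, via bridged lactone cycloadduct 12 (not isolated)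
Conditions: PhMe, 90 → 110 °C, sealed tube
Reagents that add atoms: none
Why: This is an inverse-electron-demand Diels–Alder reaction of an electron-poor 2-pyrone with an electron-rich heteroatom-substituted alkyne, followed by cycloreversion with loss of CO2; the closest known reaction types are the pyrone-to-benzene benzannulation with alkynes and the polar benzannulations of siloxyalkynes. Bond formation is asynchronous: the alkyne carbon β to oxygen, which carries the pyrrole, attacks the electrophilic C6 of 2, and the developing ketenium carbon closes onto C3. The six-membered carbocycle of 12 is thus closed by an intermolecular (4+2) cycloaddition that forms C5–C6 and C1–C2 (phenol numbering). The 2-oxabicyclo[2.2.2]octadienone 12 then ejects CO2 in a retro-(4+2) step, which turns that carbocycle into the benzene ring of 13. The two bridgehead stereocentres of 12 arise as a racemate and vanish on aromatisation, so no stereocontrol is required. The selectivity needed is regiochemical, with the silyloxy carbon next to the brominated pyrone carbon, and the matched polarisation of the partners secures it: the ynol ether β-carbon is the nucleophilic terminus and C6 the electrophilic diene terminus, as with enol ethers and brominated 2-pyrones. The silyl ynol ether cannot lose an alkene by retro-ene fragmentation, the bulky silyl group retards the 1,3-shift to a silylketene, the carbamate keeps the pyrrole from acting as a nucleophile, and the C–Br bonds are inert to purely thermal conditions.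

Step 7
Reactants: 13 tert-butyl 2-[3,5-dibromo-2-(triisopropylsilyloxy)phenyl]pyrrole-1-carboxylate
Product: 15 2,4-dibromo-6-(1H-pyrrol-2-yl)phenol, via N-unprotected silyl ether 14 (not isolated)
Conditions: NaOMe (0.2 equiv), MeOH/THF, rt; then Bu4NF, THF, 0 °C → rt; aq. NH4Cl
Reagents that add atoms: none
Why: Catalytic methoxide transesterifies the N-acylpyrrole-type carbamate, for which pyrrolide is a good leaving group, and fluoride then cleaves the aryl silyl ether, whose dibromophenoxide is a stabilised leaving group; both are standard deprotections and leave the aryl bromides untouched.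

Step 8
Reactants: 15 2,4-dibromo-6-(1H-pyrrol-2-yl)phenol
Product: 16 pentabromopseudilin, 2,4-dibromo-6-(3,4,5-tribromo-1H-pyrrol-2-yl)phenol
Conditions: NBS (3.0 equiv), THF, −78 °C → rt; aq. Na2S2O3
Reagents that add atoms: N-bromosuccinimide, O=C1CCC(=O)N1Br
Why: Exhaustive electrophilic aromatic bromination of a 2-arylpyrrole; the pyrrole is far more nucleophilic than the phenol ring, whose ortho and para positions are already brominated, and three equivalents fill C5', C3' and C4', so no regiochemical choice arises. The reductive work-up should return any transient O- or ipso-brominated dienone to the phenol.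

## Compound list

1 | coumalic acid (2-oxo-2H-pyran-5-carboxylic acid) | O=C(O)c1ccc(=O)oc1 | starting material
2 | 3,5-dibromo-2H-pyran-2-one | O=c1occ(Br)cc1Br | intermediate
3 | pyrrole | c1cc[nH]c1 | starting material
4 | 2-bromo-1H-pyrrole | Brc1ccc[nH]1 | intermediate (not isolated)
5 | tert-butyl 2-bromopyrrole-1-carboxylate | CC(C)(C)OC(=O)n1cccc1Br | intermediate
6 | ethynyltrimethylsilane | C#C[Si](C)(C)C | starting material
7 | tert-butyl 2-[(trimethylsilyl)ethynyl]pyrrole-1-carboxylate | CC(C)(C)OC(=O)n1cccc1C#C[Si](C)(C)C | intermediate
8 | tert-butyl 2-ethynylpyrrole-1-carboxylate | C#Cc1cccn1C(=O)OC(C)(C)C | intermediate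
9 | lithium acetylide of 8, lithium [1-(tert-butoxycarbonyl)pyrrol-2-yl]ethynide | [Li+].[C-]#Cc1cccn1C(=O)OC(C)(C)C | intermediate (not isolated)
10 | lithium ynolate, lithium 2-[1-(tert-butoxycarbonyl)pyrrol-2-yl]ethynolate | [Li+].[O-]C#Cc1cccn1C(=O)OC(C)(C)C | intermediate (not isolated)
11 | tert-butyl 2-[(triisopropylsilyloxy)ethynyl]pyrrole-1-carboxylate | CC(C)[Si](OC#Cc1cccn1C(=O)OC(C)(C)C)(C(C)C)C(C)C | intermediate
12 | tert-butyl 2-[4,7-dibromo-3-oxo-5-(triisopropylsilyloxy)-2-oxabicyclo[2.2.2]octa-5,7-dien-6-yl]pyrrole-1-carboxylate (racemic) | O=C1OC2C(Br)=CC1(Br)C(O[Si](C(C)C)(C(C)C)C(C)C)=C2c1cccn1C(=O)OC(C)(C)C | intermediate (not isolated)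
13 | tert-butyl 2-[3,5-dibromo-2-(triisopropylsilyloxy)phenyl]pyrrole-1-carboxylate | CC(C)[Si](Oc1c(Br)cc(Br)cc1-c1cccn1C(=O)OC(C)(C)C)(C(C)C)C(C)C | intermediate
14 | 2-[3,5-dibromo-2-(triisopropylsilyloxy)phenyl]-1H-pyrrole | CC(C)[Si](Oc1c(Br)cc(Br)cc1-c1ccc[nH]1)(C(C)C)C(C)C | intermediate (not isolated)
15 | 2,4-dibromo-6-(1H-pyrrol-2-yl)phenol | Oc1c(Br)cc(Br)cc1-c1ccc[nH]1 | intermediate
16 | pentabromopseudilin, 2,4-dibromo-6-(3,4,5-tribromo-1H-pyrrol-2-yl)phenol | Oc1c(Br)cc(Br)cc1-c1[nH]c(Br)c(Br)c1Br | target

## Step count and risk

Total step count: 8. Longest linear sequence: 7 steps (3 to 16, steps 2–8); the pyrone branch (1 to 2) is one step and joins at step 6.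

**Step 6 (key step).**
- What may go wrong: the hindered siloxyalkyne may isomerise to a silylketene or oligomerise before it finds the pyrone. The cycloaddition may be slow because silyl and carbamate groups flank the triple bond. Regiocontrol may leak if the heteroaryl substituent perturbs the polarisation. The carbamate oxygen may capture the ketenium-like terminus with loss of isobutene.
- Fallback: this sets out from 5 and returns at 13, replacing the ring construction by a cross-coupling. Bromide 5 would be borylated (bis(pinacolato)diboron, Pd(dppf)Cl2, KOAc, dioxane) to tert-butyl 2-(4,4,5,5-tetramethyl-1,3,2-dioxaborolan-2-yl)pyrrole-1-carboxylate F1. Commercial 2,4-dibromophenol would be iodinated at its free ortho position (NIS, cat. TsOH) to 2,4-dibromo-6-iodophenol F2 and silylated (TIPSOTf, 2,6-lutidine) to (2,4-dibromo-6-iodophenoxy)triisopropylsilane F3. Suzuki coupling of F1 with F3 (Pd(PPh3)4, aq. Na2CO3, DME, 70 °C), selective for the C–I bond over the two C–Br bonds, would give 13.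

**Step 5.**
- What may go wrong: tert-butoxide or the peroxide anion may cleave or transfer the carbamate at 0 °C. Oxygen transfer to the acetylide may be incomplete. Silylation may occur on carbon. The product may hydrolyse on acidic silica.
- Fallback: this sets out from 5 and returns at 15, taking the ynol ether C–O bond from a reagent instead of making it by oxidation. Ethoxyacetylene, n-BuLi and ZnCl2 would give (ethoxyethynyl)zinc chloride F4 in the flask. Negishi coupling with 5 (Pd(PPh3)4, THF, rt) would give tert-butyl 2-(ethoxyethynyl)pyrrole-1-carboxylate F5. Cycloaddition of F5 with 2 below 80 °C, to stay under the retro-ene threshold of an alkyl ynol ether, would pass through tert-butyl 2-(4,7-dibromo-5-ethoxy-3-oxo-2-oxabicyclo[2.2.2]octa-5,7-dien-6-yl)pyrrole-1-carboxylate F6 and give, after loss of CO2, tert-butyl 2-(3,5-dibromo-2-ethoxyphenyl)pyrrole-1-carboxylate F7. BBr3 (CH2Cl2, −78 → 0 °C) would then cleave the ethyl ether and the carbamate to give 15.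

**Step 7.**
- What may go wrong: methanolysis of the carbamate may be slow next to the ortho-disubstituted aryl group. Early loss of the silyl group would give an acidic phenol that neutralises the catalytic methoxide and stalls the carbamate cleavage. The freed phenoxide may attack any remaining carbamate and give mixtures. The silyl group may migrate from oxygen to the pyrrole nitrogen. The electron-rich product may oxidise in basic solution in air.
- Fallback: this sets out from 13 and returns at 15, using the neighbouring-group reaction instead of avoiding it. Bu4NF alone (THF, rt → 50 °C) would free the phenoxide, which closes onto the carbamate carbonyl and expels tert-butoxide to give the cyclic carbamate 7,9-dibromo-5H-pyrrolo[1,2-c][1,3]benzoxazin-5-one F8, a stable compound that can be purified. LiOH in THF/H2O followed by acidification would open the ring and decarboxylate the carbamic acid to 15.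

**Step 2.**
- What may go wrong: the pyrrole may be brominated more than once, and the unprotected bromopyrrole may decompose before it is acylated.
- Fallback: this sets out from 3 and returns at 7, reversing the order of protection and halogenation. Pyrrole would be acylated (Boc2O, DMAP, MeCN) to tert-butyl pyrrole-1-carboxylate F9. Directed lithiation with lithium 2,2,6,6-tetramethylpiperidide (THF, −78 °C) would give tert-butyl 2-lithiopyrrole-1-carboxylate F10 in the flask, and iodine would give tert-butyl 2-iodopyrrole-1-carboxylate F11. F11 would take the place of 5 in the Sonogashira coupling with 6 and give 7.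

## Further compounds

F1 | step 6 | tert-butyl 2-(4,4,5,5-tetramethyl-1,3,2-dioxaborolan-2-yl)pyrrole-1-carboxylate | CC(C)(C)OC(=O)n1cccc1B1OC(C)(C)C(C)(C)O1
F2 | step 6 | 2,4-dibromo-6-iodophenol | Oc1c(Br)cc(Br)cc1I
F3 | step 6 | (2,4-dibromo-6-iodophenoxy)triisopropylsilane | CC(C)[Si](Oc1c(Br)cc(Br)cc1I)(C(C)C)C(C)C
F4 | step 5 | (ethoxyethynyl)zinc chloride | CCOC#C[Zn]Cl
F5 | step 5 | tert-butyl 2-(ethoxyethynyl)pyrrole-1-carboxylate | CCOC#Cc1cccn1C(=O)OC(C)(C)C
F6 | step 5 | tert-butyl 2-(4,7-dibromo-5-ethoxy-3-oxo-2-oxabicyclo[2.2.2]octa-5,7-dien-6-yl)pyrrole-1-carboxylate (racemic) | CCOC1=C(c2cccn2C(=O)OC(C)(C)C)C2OC(=O)C1(Br)C=C2Br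
F7 | step 5 | tert-butyl 2-(3,5-dibromo-2-ethoxyphenyl)pyrrole-1-carboxylate | CCOc1c(Br)cc(Br)cc1-c1cccn1C(=O)OC(C)(C)C
F8 | step 7 | 7,9-dibromo-5H-pyrrolo[1,2-c][1,3]benzoxazin-5-one | O=C1Oc2c(Br)cc(Br)cc2-c2cccn12
F9 | step 2 | tert-butyl pyrrole-1-carboxylate | CC(C)(C)OC(=O)n1cccc1
F10 | step 2 | tert-butyl 2-lithiopyrrole-1-carboxylate | [Li]c1cccn1C(=O)OC(C)(C)C
F11 | step 2 | tert-butyl 2-iodopyrrole-1-carboxylate | CC(C)(C)OC(=O)n1cccc1I
A1 | alternative 1 | (E)-1-(2-methoxyphenyl)ethanone oxime | C/C(=N\O)c1ccccc1OC
A2 | alternative 1 | acetylene | C#C
A3 | alternative 1 | 2-(2-methoxyphenyl)-1H-pyrrole | COc1ccccc1-c1ccc[nH]1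
A4 | alternative 2 | ethyl N-[(E)-(3,5-dibromo-2-methoxyphenyl)methylidene]glycinate | CCOC(=O)C/N=C/c1cc(Br)cc(Br)c1OC
A5 | alternative 2 | (E)-1,2-bis(phenylsulfonyl)ethene | O=S(=O)(/C=C/S(=O)(=O)c1ccccc1)c1ccccc1
A6 | alternative 2 | ethyl 5-(3,5-dibromo-2-methoxyphenyl)-1H-pyrrole-2-carboxylate | CCOC(=O)c1ccc(-c2cc(Br)cc(Br)c2OC)[nH]1
A7 | alternative 3 | 1-vinylpyrrolidin-2-one | C=CN1CCCC1=O
A8 | alternative 3 | methyl 3,5-dibromo-2-methoxybenzoate | COC(=O)c1cc(Br)cc(Br)c1OC
A9 | alternative 3 | 5-(3,5-dibromo-2-methoxyphenyl)-3,4-dihydro-2H-pyrrole | COc1c(Br)cc(Br)cc1C1=NCCC1
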